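**Assumptions.** I number the chain from C5 (the CH2 on furan C3) to C19 (the lactone C=O). On that numbering the target is (7E,10S,11E,15R,16S). I treat the D‑fructose Shi ketone, (−)‑sparteine and isopropenyl‑Bpin as purchasable.

## Retrosynthetic overview
1. The lactone is made last. Acid‑triggered 5‑exo opening of a (15R,16R)‑epoxy methyl ester, with inversion at C16, forms the γ‑lactone and frees C15‑OH together. C10‑OH can therefore be acetylated earlier with no protecting group on C15.
2. The key disconnection is C9–C10, not the usual C10–C11 vinyl‑metal plus aldehyde. A chirality‑transfer allylboration of an E‑enal with an enantioenriched α‑substituted β‑methallylboron reagent makes the C9–C10 bond, C10(S) and the E‑C7=C8 alkene in one step.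
3. The allylboronate comes from sparteine lithiation–borylation of 3‑(3‑furyl)propyl carbamate with isopropenyl‑Bpin. The alcohol comes from 3‑bromofuran and oxetane.
4. The enal comes from geranyl acetate: epoxide‑to‑allylic‑alcohol transposition, Johnson–Claisen (E‑C15=C16, plus a C2 ester), site‑selective Shi epoxidation, then deacetylation and MnO2.
5. Ring order: the furan is purchased, the oxirane is temporary (step 4), and the γ‑lactone is formed last (step 12).

## Route

### Enal fragment (steps 1–6)

**Step 1**
- Reactants: 1, geranyl acetate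
- Product: 2, (±)‑6,7‑epoxygeranyl acetate [(E)‑5‑(3,3‑dimethyloxiran‑2‑yl)‑3‑methylpent‑2‑enyl acetate]
- Conditions: mCPBA (1.05 equiv), NaHCO3, CH2Cl2, 0 °C
- Reagents that add atoms: mCPBA, O=C(OO)c1cccc(Cl)c1
- Why: Prilezhaev epoxidation picks the electron‑rich terminal alkene because the 2,3‑alkene is inductively deactivated by the allylic acetate, and the racemic centre formed here is erased in step 3.

**Step 2**
- Reactants: 2
- Product: 3, (±)‑(E)‑6‑hydroxy‑3,7‑dimethylocta‑2,7‑dien‑1‑yl acetate
- Conditions: TMSOTf, 2,6‑lutidine, toluene, −78 °C; DBU, −78 °C to rt; then citric acid, MeOH, rt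
- Reagents that add atoms: none (the TMS group is transient)
- Why: In this silyl‑triflate‑promoted epoxide‑to‑allylic‑alcohol isomerisation (Noyori type), the C–O bond breaks at the tertiary carbon and DBU removes a methyl proton, which gives the isopropenyl carbinol under acetate‑compatible conditions.

**Step 3**
- Reactants: 3; 4, trimethyl orthoacetate
- Product: 5, methyl (4E,8E)‑10‑acetoxy‑4,8‑dimethyldeca‑4,8‑dienoate
- Conditions: MeC(OMe)3 (6 equiv), EtCO2H (10 mol %), xylenes, 140 °C, −MeOH
- Reagents that add atoms: trimethyl orthoacetate (4), CC(OC)(OC)OC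
- Why: The Johnson orthoester Claisen [3,3] shift runs through a chair TS with the chain equatorial, which gives the E‑trisubstituted C15=C16 alkene (expected >95:5), adds C18–C19 and destroys the racemic carbinol.

**Step 4**
- Reactants: 5
- Product: 6, methyl 3‑{(2R,3R)‑3‑[(E)‑5‑acetoxy‑3‑methylpent‑3‑enyl]‑2‑methyloxiran‑2‑yl}propanoate (15R,16R)
- Conditions: D‑fructose‑derived Shi ketone (0.3 equiv), Oxone, K2CO3, Bu4NHSO4, MeCN/DMM–aq borate/EDTA buffer (pH ≈ 10.5), 0 °C
- Reagents that add atoms: Oxone (KHSO5), [K+].[O-]S(=O)(=O)OO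
- Why: In the Shi asymmetric epoxidation the chiral dioxirane attacks the isolated E‑trisubstituted alkene through the spiro TS to give the (R,R)‑epoxide (about 90–95 % ee expected), and the C11=C12 alkene is left alone because the allylic acetate deactivates it.

**Step 5**
- Reactants: 6
- Product: 7, methyl 3‑{(2R,3R)‑3‑[(E)‑5‑hydroxy‑3‑methylpent‑3‑enyl]‑2‑methyloxiran‑2‑yl}propanoate
- Conditions: K2CO3 (0.3 equiv), MeOH, 0 °C to rt
- Reagents that add atoms: none
- Why: Base‑catalysed transesterification (methanolysis) removes the primary acetate, exchange at the methyl ester is degenerate, and the trisubstituted epoxide is inert to mild base.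

**Step 6**
- Reactants: 7
- Product: 8, methyl 3‑{(2R,3R)‑2‑methyl‑3‑[(E)‑3‑methyl‑5‑oxopent‑3‑enyl]oxiran‑2‑yl}propanoate (E‑enal)
- Conditions: activated MnO2 (20 equiv), CH2Cl2, rt
- Reagents that add atoms: none
- Why: MnO2 allylic oxidation is neutral and chemoselective, so it gives the enal with no E/Z leakage and no damage to the epoxide or ester.

### Allylboronate fragment (steps 7–9)

**Step 7**
- Reactants: 9, 3‑bromofuran; 10, oxetane
- Product: 11, 3‑(furan‑3‑yl)propan‑1‑ol
- Conditions: nBuLi, THF, −78 °C, 30 min; oxetane, then BF3·OEt2, −78 °C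
- Reagents that add atoms: oxetane (10), C1COC1
- Why: Br–Li exchange gives 3‑lithiofuran, which is regiostable below −70 °C, and it opens the BF3‑activated oxetane by SN2 to install the three‑carbon arm in one step.

**Step 8**
- Reactants: 11; 12, N,N‑diisopropylcarbamoyl chloride
- Product: 13, 3‑(furan‑3‑yl)propyl N,N‑diisopropylcarbamate
- Conditions: iPr2NCOCl, Et3N, CH2Cl2, reflux
- Reagents that add atoms: iPr2NCOCl (12), CC(C)N(C(C)C)C(=O)Cl
- Why: O‑carbamoylation (acyl substitution) installs the Hoppe directing and leaving group.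

**Step 9**
- Reactants: 13; 14, isopropenylboronic acid pinacol ester
- Product: 15, 2‑[(3R)‑5‑(furan‑3‑yl)‑2‑methylpent‑1‑en‑3‑yl]‑4,4,5,5‑tetramethyl‑1,3,2‑dioxaborolane
- Conditions: sBuLi (1.2 equiv), (−)‑sparteine (1.2 equiv), Et2O, −78 °C, 5 h; 14, −78 °C, 1 h; MgBr2·OEt2, then reflux, 12 h
- Reagents that add atoms: isopropenyl‑Bpin (14), C=C(C)B1OC(C)(C)C(C)(C)O1
- Why: In this Hoppe lithiation followed by a Matteson‑type 1,2‑metallate shift (lithiation–borylation), sBuLi·(−)‑sparteine removes the pro‑S α‑H under carbamate direction, boronate formation is retentive, and anti‑periplanar isopropenyl migration expels OCb with inversion to give (R)‑15 (about 96:4 er expected).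

### Union and endgame (steps 10–12)

**Step 10 (key step)**
- Reactants: 8; 15
- Product: 16, methyl 3‑{(2R,3R)‑3‑[(3E,5S,7E)‑10‑(furan‑3‑yl)‑5‑hydroxy‑3,7‑dimethyldeca‑3,7‑dienyl]‑2‑methyloxiran‑2‑yl}propanoate (10S)
- Conditions: 15 (1.2 equiv), nBuLi (1.2 equiv), THF, −78 °C, 15 min; TFAA (1.4 equiv), −78 °C, 30 min; 8 (1.0 equiv), −78 °C, 3 h; sat. NaHCO3, then triethanolamine
- Reagents that add atoms: none beyond 8 and 15 (the butyl and trifluoroacetyl groups leave with boron)
- Why: In this type‑I allylboration via an in situ borinic ester, the slimmer and more reactive boron lets the furylethyl α‑substituent sit pseudo‑equatorial in the Zimmerman–Traxler chair (giving E‑C7=C8), and syn‑SE2′ chirality transfer from (R)‑C–B delivers the allyl unit to the Si face of the enal (giving 10S) under pure reagent control, with all nBuLi consumed before the ester and epoxide are introduced.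

**Step 11**
- Reactants: 16; 17, acetic anhydride
- Product: 18, the (10S)‑acetate of 16 (epoxy methyl ester retained)
- Conditions: Ac2O, Et3N, DMAP (cat.), CH2Cl2, 0 °C
- Reagents that add atoms: acetic anhydride (17), CC(=O)OC(C)=O
- Why: DMAP‑catalysed acylation of the only free hydroxyl proceeds with retention at C10, and C15–O is still locked in the epoxide, so no selectivity question arises.

**Step 12**
- Reactants: 18
- Product: 19, 10‑acetylirciformonin B [(5S)‑5‑[(1R,4E,6S,8E)‑6‑acetoxy‑11‑(furan‑3‑yl)‑1‑hydroxy‑4,8‑dimethylundeca‑4,8‑dienyl]‑5‑methyldihydrofuran‑2(3H)‑one]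
- Conditions: CSA (0.2 equiv), CH2Cl2 with H2O (3 equiv), 0 °C to rt
- Reagents that add atoms: water, O (MeOH is lost)
- Why: In this acid‑catalysed 5‑exo‑tet epoxide opening with ester‑carbonyl participation, attack at the tertiary C16 inverts it (16R to 16S) while the C15–O bond is untouched (15R), hydrolysis of the dialkoxycarbenium ion gives the γ‑lactone, and the alternative path (water opening at C16, then lactonisation) converges on the same isomer.

## Compound list
| No. | Name | SMILES | Role |
|---|---|---|---|
| 1 | geranyl acetate | CC(=O)OC/C=C(\C)CCC=C(C)C | starting material |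
| 2 | (±)‑6,7‑epoxygeranyl acetate | CC(=O)OC/C=C(\C)CCC1OC1(C)C | intermediate |
| 3 | (±)‑(E)‑6‑hydroxy‑3,7‑dimethylocta‑2,7‑dienyl acetate | CC(=O)OC/C=C(\C)CCC(O)C(C)=C | intermediate |
| 4 | trimethyl orthoacetate | CC(OC)(OC)OC | starting material |
| 5 | methyl (4E,8E)‑10‑acetoxy‑4,8‑dimethyldeca‑4,8‑dienoate | CC(=O)OC/C=C(\C)CC/C=C(\C)CCC(=O)OC | intermediate |
| 6 | (15R,16R)‑epoxy ester acetate | CC(=O)OC/C=C(\C)CC[C@H]1O[C@]1(C)CCC(=O)OC | intermediate |
| 7 | (15R,16R)‑epoxy ester allylic alcohol | OC/C=C(\C)CC[C@H]1O[C@]1(C)CCC(=O)OC | intermediate |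
| 8 | (15R,16R)‑epoxy ester E‑enal | O=C/C=C(\C)CC[C@H]1O[C@]1(C)CCC(=O)OC | intermediate |
| 9 | 3‑bromofuran | Brc1ccoc1 | starting material |
| 10 | oxetane | C1COC1 | starting material |
| 11 | 3‑(furan‑3‑yl)propan‑1‑ol | OCCCc1ccoc1 | intermediate |
| 12 | N,N‑diisopropylcarbamoyl chloride | CC(C)N(C(C)C)C(=O)Cl | starting material |
| 13 | 3‑(furan‑3‑yl)propyl N,N‑diisopropylcarbamate | CC(C)N(C(C)C)C(=O)OCCCc1ccoc1 | intermediate |
| 14 | isopropenylboronic acid pinacol ester | C=C(C)B1OC(C)(C)C(C)(C)O1 | starting material |
| 15 | (R)‑α‑(2‑(3‑furyl)ethyl)‑β‑methallyl‑Bpin | C=C(C)[C@@H](CCc1ccoc1)B1OC(C)(C)C(C)(C)O1 | intermediate |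
| 16 | (10S,15R,16R)‑hydroxy epoxy ester | O[C@H](/C=C(\C)CC[C@H]1O[C@]1(C)CCC(=O)OC)C/C(C)=C/CCc1ccoc1 | intermediate |
| 17 | acetic anhydride | CC(=O)OC(C)=O | starting material |
| 18 | (10S,15R,16R)‑acetoxy epoxy ester | CC(=O)O[C@H](/C=C(\C)CC[C@H]1O[C@]1(C)CCC(=O)OC)C/C(C)=C/CCc1ccoc1 | intermediate |
| 19 | 10‑acetylirciformonin B | CC(=O)O[C@H](/C=C(\C)CC[C@@H](O)[C@]1(C)CCC(=O)O1)C/C(C)=C/CCc1ccoc1 | target |

## Summary
- **Total steps:** 12
- **Longest linear sequence:** 9 (steps 1–6, then 10–12)

**Three steps most likely to fail**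
1. **Step 10, the key allylboration.** The risks are the E/Z ratio with a β‑methallyl reagent, a sluggish β,β‑disubstituted enal, and epoxide survival near boron and trifluoroacetate species. Minor diastereomers arising from the imperfect ee of 6 and 15 are remote (1,6‑related) and may need HPLC.
   - Fallback: separate bond formation from stereocontrol. Add the α‑selective, geometry‑retentive allylbarium reagent made from (E)‑6‑(3‑furyl)‑2‑methylhex‑2‑enyl chloride to 8, which gives racemic C10. Then oxidise with DMP to the dienone and reduce with CBS to set 10S.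
2. **Step 9, lithiation–borylation next to a furan.** The risks are competing furan C2/C5 metalation by sBuLi and erosion of er.
   - Fallback: make the boronate by Matteson asymmetric homologation. Hydroborate 3‑vinylfuran, form the chiral‑diol (DICHED) boronate, treat with LiCHCl2/ZnCl2, then displace the α‑chloride with isopropenylMgBr. The stereocentre is then substrate‑controlled and no alkyllithium base meets the furan.
3. **Step 12, the late acid‑triggered lactonisation.** The risks are SN1 leakage at C16, Meinwald rearrangement, and acid stress on the allylic acetate and furan.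
   - Fallback: lactonise early by treating 6 with CSA. Mask C15‑OH as a TES ether, carry the lactone through steps 5, 6, 10 and 11, and finish with HF·pyridine. This costs two extra steps.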